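At early times both earlier runs moved fast. In teal, with reagent in excess, substrate read 0% by 0.125 d. Green lost 0.111 M of substrate by 2.50 d, about its reagent charge of 0.11 M, so I took one reagent per substrate. I wrote this note for whoever took over the bench.

| flask | substrate | reagent | remark | time |
|---|---|---|---|---|
| green | 0.25 M | 0.11 M | run made earlier |  |
| teal | 0.25 M | 1.1 M | run made earlier |  |
| maple | 0.25 M | 0.0800 M |  | 2.5 d |
| birch | 0.25 M | 0.250 M |  | 2.5 d |
| ash | 0.25 M | 0.800 M |  | 2.5 d |

- green (time / d: target / %, substrate / %): 0.208: 6.5, 60.5; 0.333: 6.7, 57.3; 0.500: 6.2, 56.9; 0.625: 4.7, 55.5; 1.04: 3.7, 56.5; 1.67: 1.2, 56.7; 2.50: 0.6, 55.4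
- teal (time / d: target / %, substrate / %): 0.125: 19.0, 0; 0.417: 14.5, 0; 0.625: 9.5, 0; 1.04: 4.5, 0.2; 1.67: 3.4, 0; 2.08: 1.1, 0; 2.50: 0.4, 0

(each reading ± 0.5 percentage points)

- "hardly changes" means that all values lie within two and a half points (for a concentration: within two and a half percent of the largest)

* [target] at the end for maple, birch, ash, in this order
* how that number moves from the first to the last of them (hardly changes / falls, then rises / rises, then falls / falls all the way / rises all the way)

Teal's target fell from 19.0% to 1.1% between 0.125 d and 2.08 d, a first-order loss of 1.46 d⁻¹. Running that back to the start gave 22.8%. I called this the target share, or selectivity: the fraction of the substrate used that becomes target. My zero was an even split, where target takes half, and teal read less than that.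

The share times the charge of the limiting reagent gives what a flask makes. In maple, where reagent is limiting, that was 0.0182 M, and in ash, where substrate is limiting, 0.0570 M. Over 2.5 d, 2.62% of it survives, so I expected 4.77 × 10⁻⁴ M in maple and 0.00149 M in ash. I put birch, with equal charges, above ash without a figure, since target arrives late there.

I told my successor not to read levelled substrate as a stable flask, and to take the flask off then instead of leaving it to stand. Green's substrate held near 56.9% from 0.500 d while its target went from 6.2% to 0.6%.

The forecast gave 0.0011 M, 0.0042 M and 0.0017 M, a row that rises, then falls, with birch highest since “the second-order tail keeps feeding target late”. Its maple and ash figures stood above mine.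

The flasks gave 6.88 × 10⁻⁴ M, 0.00286 M and 0.00199 M, a row that rises, then falls.

    substrate + reagent → intermediate A (k = 0.0340 L mol⁻¹ min⁻¹)
    target → over-reaction product (k = 9.40 × 10⁻⁴ min⁻¹)
    intermediate A ⇌ intermediate B (K = 0.380, k = 0.00720 min⁻¹)
    substrate + reagent → target (k = 0.0100 L mol⁻¹ min⁻¹)

The largest single effect I found on maple's end value was the turning of target into over-reaction product. With that step taken away, maple ended at 0.0182 M instead of 6.88 × 10⁻⁴ M, and the share times the reagent charge gives 0.0182 M for that run. The same run for ash, with the share times the substrate charge at 0.0570 M, ended at 0.0568 M.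

The data were computed from invented constants, noise included.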